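## Analysis of the target

Compound 11 is a single benzene ring (ring A) with a free hydroxyl on C1, methoxy groups on C2 and C4, and an unbranched, saturated twenty-one-carbon chain (C1' to C21') on C6; C3 and C5 carry hydrogen. There is no stereocentre and no second ring, so the problem is one of regiochemistry on ring A and of joining a long lipid chain to a small polar head. The three oxygens of the 1,2,4-trioxygenated array must be told apart: the one on C1, flanked by the chain and the C2 methoxy group, stays free while the other two are methylated. The chain stands ortho to the hydroxyl but meta to both methoxy groups, which is not where electrophilic substitution of a 2,4-dimethoxyphenol would place it, because C3 and C5 are far more activated than C6. The sensitive group is the para-methoxyphenol itself, which is easily oxidised to a quinone; it should stay masked until the last step, and anodic chemistry on this ring is to be avoided. Practical difficulty comes from the chain: odd-numbered C21 building blocks are scarce, and waxy long-chain intermediates are poorly soluble and hard to separate from one another. The strategy rests on the fact that the chain can be cut between C2' and C3' into a two-carbon arm on C6 and a nineteen-carbon unit, each the alkyl residue of a carboxylic acid after decarboxylation, the second being the cheap even-numbered acid 8. In addition, the C1 oxygen, C6 and the three-carbon acid that carries the arm together form a dihydrocoumarin whose aryl part, without the C1 oxygen, is a 3,5-dimethoxyphenyl group symmetric about the C6–C3 axis, so that C1 and C5 are equivalent.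

## Retrosynthetic reasoning

**11 to 10.** The C1 oxygen is capped as the benzyl ether 10. The cap is needed because a free hydroxyl ortho to the arm would attack the activated carbonyl of the redox-active ester and re-close the lactone, and because the free para-methoxyphenol would not survive handling through the sequence. The forward reaction, hydrogenolysis, has to cleave one benzylic C–O bond in a molecule that otherwise holds only an arene, two methyl ethers and an alkane chain.

**10 to 7 and 9.** The one skeletal bond to be made is C2'–C3' of 10. Cutting it gives two primary alkyl fragments, each a carboxylic acid less its carboxyl group, that is, the esters 7 and 9 of N-hydroxyphthalimide 6.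
- A cut at the ring (C6–C1') would need a metal-catalysed coupling at a di-ortho-substituted, electron-rich aryl carbon and an odd-numbered C21 chain reagent.
- A cut at C1'–C2' would need a stabilised benzylic radical, prone to dimerise, and again an odd-numbered C21 acid.
- The cut at C2'–C3' pairs two unstabilised primary radicals of like reactivity, draws the long piece from the even-numbered acid 8, and leaves on the ring exactly the three-carbon acid arm that is needed anyway to bring in the C1 oxygen.

The forward reaction has to generate both radicals by reductive decarboxylation and join them under nickel catalysis with cross- over homo-coupling. It must run at a cathode, because the trioxygenated ring would be oxidised at the anode potential of a classical Kolbe electrolysis.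

**7 to 5 and 6; 9 to 8 and 6.** Both esters are cut at the acyl–O bond. The forward reactions are carbodiimide esterifications, which only have to activate a primary carboxylic acid in the presence of ethers.

**5 to 2.** Acid 5 is traced to lactone 2 by cutting the benzyl–O bond and re-forming the aryl ester C–O bond. In the forward sense, hydroxide opens 2 to the phenoxide carboxylate 3, both oxygens are benzylated to 4, and the benzyl ester alone is saponified, so that only the phenol keeps its benzyl group. Nothing is gained in skeleton; what is gained is that the C1 oxygen and the acid arm, tied together in 2, are released in differentiated form.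

**2 to 1.** Lactone 2 is cut at the bond between ring carbon C1 and the lactone oxygen, which leads to the commercial acid 1. Because the 3,5-dimethoxyphenyl ring of 1 is symmetric, the two carbons ortho to the arm are equivalent, each para to one methoxy group and ortho to the other, and the tethered carboxyl can reach only these. The carbon between the methoxy groups, the other activated site, is out of its reach. The forward reaction is an oxidative C–H lactonisation that has to stop at the lactone; this is helped by the new oxygen being acylated and therefore a poorer donor than a free hydroxyl.

## Alternatives that were turned down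

Alternative 1: Ring A is built by cycloaddition and aromatisation.
- Disconnection: C5–C6 and C1–C2, giving the oxygenated diene 1,3-dimethoxy-1-(trimethylsilyloxy)buta-1,3-diene A1 and the acetylenic ketone pentacos-3-yn-2-one A2, in which an acetyl group stands in for the C1 oxygen.
- Forward key step: the nucleophilic CH2 terminus of A1 attacks the chain-bearing alkyne carbon of A2, the ketene-acetal carbon bonds to the acyl-bearing one, and the Diels–Alder adduct aromatises by loss of its alkoxy and silyl groups to 1-(2-hydroxy-4-methoxy-6-heneicosylphenyl)ethan-1-one A3. O-Methylation of the chelated hydroxyl, Baeyer–Villiger oxidation of the acetyl group and cleavage of the resulting aryl ester would lead to 11.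
- For it: the polarisation of both partners fixes the whole substitution pattern in one step, the three oxygens emerge differentiated, and there is no statistical coupling and no electrochemical cell. On regiochemical elegance it is at least the equal of the chosen route.
- Against it: A2 is a β-alkyl ynone, a sluggish dienophile for a diene that is moisture-sensitive and decomposes on prolonged heating. A2 must itself be made over several steps from a long-chain terminal alkyne that is not a bulk chemical. The acetyl marker must then be exchanged for oxygen by a peracid oxidation on a very electron-rich ring.
- Comparison: about eight steps against six. The chosen route buys ring A ready-made in 1 and spends its one risky step on the only skeletal bond that has to be made, where this alternative builds six ring carbons that can be purchased.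

Alternative 2: A polyketide-style fold.
- Disconnection: C1–C6, leading to the diketo-dioxinone 6-(2,4-dioxopentacosyl)-2,2-dimethyl-4H-1,3-dioxin-4-one A4.
- Forward key step: thermolysis of A4 in an alcoholic medium releases the open-chain methyl 3,5,7-trioxooctacosanoate A5. Its ester-flanked methylene adds in an aldol fashion to the chain-bearing ketone, and dehydration and enolisation give methyl 2,4-dihydroxy-6-heneicosylbenzoate A6, in which the ester carbon marks C1.
- For it: the regiochemistry is fully programmed, the C2 and C4 oxygens arise automatically, and no cross-selectivity problem exists. The long piece comes from an even-numbered C22 fatty acid derivative, so on raw material it is as good as the chosen route.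
- Against it: the target has oxygen, not carbon, on C1. After methylation of both hydroxyls, the ester of A6, hindered by two ortho substituents, must be reduced to the aldehyde level, oxidised in a Dakin or Baeyer–Villiger step and hydrolysed. These are three or four redox operations on an oxidation-prone ring. A4 also requires two low-temperature enolate acylations, the second with a waxy acyl donor.
- Comparison: roughly nine to ten steps. This alternative is stronger in regiochemical certainty; the chosen strategy offers in its place an oxygen on C1 from the second compound onward and a far shorter sequence.

Alternative 3: Thermal ring expansion of a four-membered ring.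
- Disconnection: C4–C5, leading to 4-(tert-butyldimethylsilyloxy)-3-methoxy-4-(tricos-1-en-2-yl)cyclobut-2-en-1-one A7.
- Forward key step: heating A7 triggers a four-electron electrocyclic opening followed by a six-electron closure (Moore rearrangement) that joins the former carbonyl carbon to the terminal CH2 of the alkenyl group. Tautomerisation gives 4-(tert-butyldimethylsilyloxy)-3-heneicosyl-5-methoxyphenol A8. Methylation of the new C4 hydroxyl and desilylation would finish the synthesis.
- For it: A8 carries the C1 and C4 oxygens already differentiated, one silylated and one free, by the mechanism itself. On this point it is stronger than the chosen route, which differentiates by protecting-group handling. The cascade is unimolecular and has no selectivity issue.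
- Against it: A7 needs a methoxy-substituted cyclobutenedione, several steps from a squarate ester, and a 2-metallated long-chain 1-alkene whose C23 precursor needs its own multistep synthesis. A8 is a hydroquinone monoether, even more oxidation-prone than 11, and two further steps follow it.
- Comparison: about ten steps. The chosen strategy offers purchased ring carbons, a purchased chain, and exposure of the oxidation-sensitive phenol only in the final step.

Key step: step 5

Remark on the chemistry: the chain is taken as the unbranched n-heneicosyl group drawn in the SMILES, the molecule has no stereocentre, and compounds 1, 6 and 8 are taken as purchased.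

## Route

Step 1
Reactants: 1 3-(3,5-dimethoxyphenyl)propanoic acid
Product: 2 6,8-dimethoxychroman-2-one (6,8-dimethoxy-3,4-dihydrocoumarin)
Conditions: PhI(OCOCF3)2 (1.1 equiv), BF3·OEt2 (1.5 equiv), CF3CO2H/CH2Cl2, 0 °C to rt, 0.02 M
Reagents that add atoms: none
Why: Hypervalent-iodine oxidative C–H lactonisation of a 3-arylpropanoic acid, a known route to methoxy-substituted dihydrocoumarins: the ring is oxidised to its radical cation, the tethered carboxyl adds at the ortho carbon (para to one methoxy group) through a six-membered transition state, and a second oxidation with loss of a proton restores the arene. Both ortho carbons of the symmetric ring are equivalent and the carbon between the methoxy groups cannot be reached, so only one lactone can form; high dilution suppresses intermolecular aryl–aryl coupling.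

Step 2
Reactants: 2 6,8-dimethoxychroman-2-one
Product: 5 3-(2-(benzyloxy)-3,5-dimethoxyphenyl)propanoic acid, via dipotassium phenoxide carboxylate 3 (not isolated), via benzyl ether benzyl ester 4 (not isolated)
Conditions: KOH (powdered, 5 equiv), DMSO, Ar, rt; BnBr (2.5 equiv), rt; then aq KOH, 70 °C; aq HCl to pH 2
Reagents that add atoms: benzyl bromide, BrCc1ccccc1; potassium hydroxide, [K+].[OH-]
Why: Hydroxide opens the aryl ester to the dianion 3, Williamson alkylation of both oxygens in the dipolar aprotic medium gives 4, and saponification removes only the ester benzyl group because the aryl benzyl ether is inert to hydroxide. Working under argon protects the electron-rich phenoxide from air oxidation.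

Step 3
Reactants: 5 3-(2-(benzyloxy)-3,5-dimethoxyphenyl)propanoic acid; 6 N-hydroxyphthalimide
Product: 7 1,3-dioxoisoindolin-2-yl 3-(2-(benzyloxy)-3,5-dimethoxyphenyl)propanoate
Conditions: DIC (1.1 equiv), DMAP (10 mol %), CH2Cl2, 0 °C to rt
Reagents that add atoms: none
Why: Steglich-type carbodiimide esterification of an unhindered primary acid with the acidic N–OH group; the benzyl ether blocks the lactonisation that a free ortho hydroxyl would undergo with the active ester.

Step 4
Reactants: 8 eicosanoic acid; 6 N-hydroxyphthalimide
Product: 9 1,3-dioxoisoindolin-2-yl eicosanoate
Conditions: DIC (1.1 equiv), DMAP (10 mol %), CH2Cl2/THF, rt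
Reagents that add atoms: none
Why: The same carbodiimide esterification on a saturated fatty acid; the THF co-solvent keeps the waxy acid in solution and the product should crystallise readily.

Step 5
Reactants: 7 1,3-dioxoisoindolin-2-yl 3-(2-(benzyloxy)-3,5-dimethoxyphenyl)propanoate; 9 1,3-dioxoisoindolin-2-yl eicosanoate
Product: 10 2-(benzyloxy)-1-heneicosyl-3,5-dimethoxybenzene
Conditions: 7 (1 equiv), 9 (3 equiv), NiCl2(dme) (20 mol %), 2,2':6',2''-terpyridine (20 mol %), AgNO3 (30 mol %), NaI, DMF/THF, Mg anode, RVC cathode, constant current, rt, undivided cell; aq HCl work-up
Reagents that add atoms: none
Why: This is the nickel-electrocatalytic doubly decarboxylative sp3–sp3 coupling of two redox-active esters, a known reaction type for pairs of primary acids. Each N-acyloxyphthalimide accepts one electron at the silver-coated cathode or from reduced nickel, its N–O bond breaks, and loss of phthalimide anion and CO2 leaves a primary radical: the 2-arylethyl radical from 7 and the nonadecyl radical from 9. The terpyridine-bound nickel formed from NiCl2(dme), cycling through its monovalent, divalent and trivalent states, captures the two radicals in turn, and the dialkyl trivalent nickel species reductively eliminates the C2'–C3' bond. The magnesium anode supplies the electrons, so the ring never meets an oxidising potential; the closest classical relative is mixed Kolbe electrolysis, run here in the reductive sense. No ring is closed and no stereocentre is formed, so no mode of closure and no stereocontrol element is involved. The only selectivity needed is cross- over homo-coupling, and since both radicals are unstabilised primary ones of like reactivity it is driven statistically by the threefold excess of the cheap ester 9. The two homodimers, a hydrocarbon wax and a much more polar bis-aryl ether, differ strongly from 10 in size and polarity and should separate on silica. The benzyl ether, the methoxy groups and the electron-rich ring are inert to the mild cathodic conditions.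

Step 6
Reactants: 10 2-(benzyloxy)-1-heneicosyl-3,5-dimethoxybenzene
Product: 11 6-heneicosyl-2,4-dimethoxyphenol
Conditions: H2 (1 atm), Pd/C (10 wt %), EtOAc/EtOH, rt; work-up under Ar
Reagents that add atoms: none
Why: Hydrogenolysis of an aryl benzyl ether over Pd/C cleaves only the benzylic C–O bond; methyl ethers, the arene and the alkane chain are untouched, and the ethyl acetate co-solvent keeps the waxy substrate dissolved.

## Compound list

1 | 3-(3,5-dimethoxyphenyl)propanoic acid | COc1cc(CCC(=O)O)cc(OC)c1 | starting material
2 | 6,8-dimethoxychroman-2-one (6,8-dimethoxy-3,4-dihydrocoumarin) | COc1cc2CCC(=O)Oc2c(OC)c1 | intermediate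
3 | dipotassium 3-(3,5-dimethoxy-2-oxidophenyl)propanoate (ring-opened phenoxide carboxylate, formed in the flask in step 2) | COc1cc(CCC(=O)[O-])c([O-])c(OC)c1.[K+].[K+] | intermediate
4 | benzyl 3-(2-(benzyloxy)-3,5-dimethoxyphenyl)propanoate (formed in the flask in step 2) | COc1cc(CCC(=O)OCc2ccccc2)c(OCc2ccccc2)c(OC)c1 | intermediate
5 | 3-(2-(benzyloxy)-3,5-dimethoxyphenyl)propanoic acid | COc1cc(CCC(=O)O)c(OCc2ccccc2)c(OC)c1 | intermediate
6 | N-hydroxyphthalimide | O=C1c2ccccc2C(=O)N1O | starting material
7 | 1,3-dioxoisoindolin-2-yl 3-(2-(benzyloxy)-3,5-dimethoxyphenyl)propanoate | O=C(CCc1cc(OC)cc(OC)c1OCc1ccccc1)ON1C(=O)c2ccccc2C1=O | intermediate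
8 | eicosanoic acid | CCCCCCCCCCCCCCCCCCCC(=O)O | starting material
9 | 1,3-dioxoisoindolin-2-yl eicosanoate | CCCCCCCCCCCCCCCCCCCC(=O)ON1C(=O)c2ccccc2C1=O | intermediate
10 | 2-(benzyloxy)-1-heneicosyl-3,5-dimethoxybenzene | CCCCCCCCCCCCCCCCCCCCCc1cc(OC)cc(OC)c1OCc1ccccc1 | intermediate
11 | 6-heneicosyl-2,4-dimethoxyphenol | CCCCCCCCCCCCCCCCCCCCCc1cc(OC)cc(OC)c1O | target

## Step count and least certain steps

Total step count: 6. Longest linear sequence: 5 steps (steps 1, 2, 3, 5 and 6 from 1); step 4 is a one-step branch from 8.

**Step 5 (key step).** The most likely failures are three. The first is statistical homo-coupling and simple reductive decarboxylation of the limiting ester 7, which lower the cross-coupling share. The second is hydrogen-atom transfer from the benzylic ether methylene to the primary 2-arylethyl radical through a seven-membered transition state before nickel captures it, which would shorten the arm to an ethyl group and damage the protecting group. The third is precipitation of the waxy ester 9 from the polar medium with passivation of the cathode. Fallback, from 5: reduction of the carboxyl group (BH3·THF, THF, 0 °C to rt) should give 3-(2-(benzyloxy)-3,5-dimethoxyphenyl)propan-1-ol F1. Appel bromination (CBr4, PPh3, CH2Cl2, 0 °C) should give 2-(benzyloxy)-1-(3-bromopropyl)-3,5-dimethoxybenzene F2. Copper-catalysed alkyl–alkyl coupling of F2 with commercial octadecylmagnesium chloride (Li2CuCl4 cat., THF, −10 °C to rt) would then form the C3'–C4' bond instead and come back to the route at 10. This is a two-electron substitution with no free radicals, so neither statistical coupling nor hydrogen-atom transfer can interfere, at the price of two more steps.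

**Step 1.** Over-oxidation of the lactone, whose ring is still electron-rich, toward quinone-type products by oxidative demethylation is possible, as is intermolecular aryl–aryl coupling of the radical cation at the carbon between the methoxy groups when the concentration is too high. Fallback, from 1: bromination with N-bromosuccinimide (MeCN, 0 °C) is expected to go ortho to the arm and para to a methoxy group and give 3-(2-bromo-3,5-dimethoxyphenyl)propanoic acid F3. Hydroxylation of the aryl bromide (Pd2(dba)3, t-BuXPhos, KOH, dioxane/H2O, 100 °C; then aq HCl) should give 3-(2-hydroxy-3,5-dimethoxyphenyl)propanoic acid F4, which should close to the lactone on warming with p-TsOH in toluene and so come back to the route at 2. This replaces the one-step oxidation by a halogenation and a two-electron C–O coupling and avoids radical cations.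

**Step 2.** Air oxidation of the para-methoxyphenoxide 3 in the strongly basic medium, competing C-benzylation of the phenoxide, and incomplete saponification of the lipophilic ester 4 are the risks. Fallback, from 2: acid-catalysed methanolysis (MeOH, cat. H2SO4, reflux) should open the lactone without forming a phenoxide and give methyl 3-(2-hydroxy-3,5-dimethoxyphenyl)propanoate F5. Mitsunobu benzylation (BnOH, PPh3, DIAD, THF, 0 °C to rt) should give methyl 3-(2-(benzyloxy)-3,5-dimethoxyphenyl)propanoate F6. Saponification (LiOH, THF/H2O, rt) then comes back to the route at 5.

**Step 6.** Slow or incomplete hydrogenolysis is possible because the waxy ether dissolves poorly in the protic solvents that favour the reaction and because traces of iodide or silver from the electrolysis may poison the catalyst. Air oxidation of the freed phenol during isolation is the other risk. Fallback, from 10: Lewis-acid debenzylation with BCl3 and pentamethylbenzene as cation scavenger (CH2Cl2, −78 °C) should cleave the benzyl ether in preference to the methyl ethers and give 11 directly; no new compound lies on the way.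

## Further compounds

F1 | step 5 | 3-(2-(benzyloxy)-3,5-dimethoxyphenyl)propan-1-ol | OCCCc1cc(OC)cc(OC)c1OCc1ccccc1
F2 | step 5 | 2-(benzyloxy)-1-(3-bromopropyl)-3,5-dimethoxybenzene | BrCCCc1cc(OC)cc(OC)c1OCc1ccccc1
F3 | step 1 | 3-(2-bromo-3,5-dimethoxyphenyl)propanoic acid | COc1cc(CCC(=O)O)c(Br)c(OC)c1
F4 | step 1 | 3-(2-hydroxy-3,5-dimethoxyphenyl)propanoic acid | COc1cc(CCC(=O)O)c(O)c(OC)c1
F5 | step 2 | methyl 3-(2-hydroxy-3,5-dimethoxyphenyl)propanoate | COC(=O)CCc1cc(OC)cc(OC)c1O
F6 | step 2 | methyl 3-(2-(benzyloxy)-3,5-dimethoxyphenyl)propanoate | COC(=O)CCc1cc(OC)cc(OC)c1OCc1ccccc1
F0 | step 6 | none | none
A1 | alternative 1 | 1,3-dimethoxy-1-(trimethylsilyloxy)buta-1,3-diene (used as the mixture of geometric isomers at the ketene acetal) | C=C(OC)C=C(OC)O[Si](C)(C)C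
A2 | alternative 1 | pentacos-3-yn-2-one | CC(=O)C#CCCCCCCCCCCCCCCCCCCCCC
A3 | alternative 1 | 1-(2-hydroxy-4-methoxy-6-heneicosylphenyl)ethan-1-one | CCCCCCCCCCCCCCCCCCCCCc1cc(OC)cc(O)c1C(C)=O
A4 | alternative 2 | 6-(2,4-dioxopentacosyl)-2,2-dimethyl-4H-1,3-dioxin-4-one | CC1(C)OC(=O)C=C(CC(=O)CC(=O)CCCCCCCCCCCCCCCCCCCCC)O1
A5 | alternative 2 | methyl 3,5,7-trioxooctacosanoate | COC(=O)CC(=O)CC(=O)CC(=O)CCCCCCCCCCCCCCCCCCCCC
A6 | alternative 2 | methyl 2,4-dihydroxy-6-heneicosylbenzoate | CCCCCCCCCCCCCCCCCCCCCc1cc(O)cc(O)c1C(=O)OC
A7 | alternative 3 | 4-(tert-butyldimethylsilyloxy)-3-methoxy-4-(tricos-1-en-2-yl)cyclobut-2-en-1-one | C=C(CCCCCCCCCCCCCCCCCCCCC)C1(O[Si](C)(C)C(C)(C)C)C(OC)=CC1=O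
A8 | alternative 3 | 4-(tert-butyldimethylsilyloxy)-3-heneicosyl-5-methoxyphenol | CCCCCCCCCCCCCCCCCCCCCc1cc(O)cc(OC)c1O[Si](C)(C)C(C)(C)C
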